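The numbers in the tables stem from a simulated flask with made-up constants; scatter was added.

The ratio of Z to X read 1.80 in elm and 1.79 in oak, alike although D was charged at 12 mM and 18 mM, while E stood near 42.0 mM and 45.0 mM. So I set two rates per D against each other: the rate of going to Z, which I took to rise with E, and the rate of going to X, which I took to ignore E. D then cancels from their ratio. At 10 °C, larch, richer in E, read 6.69 against 2.42 in ash.

| flask | D | E | temperature | remark | time |
|---|---|---|---|---|---|
| ash | 12 mM | 2.5 equiv | 10 °C | run made earlier |  |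
| elm | 12 mM | 3.5 equiv | 25 °C | run made earlier |  |
| larch | 12 mM | 5.5 equiv | 10 °C | run made earlier |  |
| oak | 18 mM | 2.5 equiv | 25 °C | run made earlier |  |
| grey | 12 mM | 2.50 equiv (fed, over 25 h) | 25 °C | all else is in the flask from the start; the feed brings no volume worth counting | 12 d |
| amber | 12 mM (fed, over 10 d) | 2.50 equiv | 25 °C | all else is in the flask from the start; the feed brings no volume worth counting | 12 d |
| violet | 12 mM | 2.50 equiv | 25 °C | everything together at the start | 12 d |
| teal | 12 mM (fed, over 10 d) | 2.50 equiv |  | the addition at −15 °C, then warmed to 25 °C; the feed brings no volume worth counting | 12 d |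

| run | time / d | Z / % | X / % | D / % |
|---|---|---|---|---|
| ash | 1.25 | 26.4 | 9.5 | 29.1 |
| ash | 2.00 | 30.4 | 11.7 | 14.7 |
| ash | 4.00 | 33.4 | 13.6 | 3.1 |
| ash | 5.00 | 34.4 | 13.5 | 1.0 |
| ash | 8.00 | 34.4 | 13.9 | 0 |
| ash | 15.0 | 34.4 | 14.2 | 0 |
| elm | 2.50 | 38.7 | 22.2 | 0.4 |
| elm | 5.00 | 39.1 | 22.2 | 0.3 |
| elm | 8.00 | 40.7 | 21.1 | 0 |
| elm | 10.0 | 39.6 | 22.4 | 0 |
| elm | 12.0 | 39.3 | 22.2 | 0 |
| elm | 15.0 | 40.0 | 22.2 | 0 |
| larch | 2.50 | 53.0 | 7.9 | 2.3 |
| larch | 4.00 | 53.2 | 7.6 | 0.3 |
| larch | 6.00 | 53.2 | 8.0 | 0.2 |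
| larch | 10.0 | 54.2 | 9.0 | 1.1 |
| larch | 15.0 | 53.5 | 8.0 | 0.8 |
| larch | 30.0 | 53.2 | 7.1 | 0 |
| oak | 1.25 | 33.6 | 18.8 | 0 |
| oak | 2.00 | 34.0 | 19.1 | 0 |
| oak | 4.00 | 33.6 | 19.4 | 0 |
| oak | 8.00 | 34.1 | 19.0 | 0 |
| oak | 15.0 | 34.1 | 18.5 | 0.4 |

(each reading ± 0.5 percentage points)

- the numbers in the tables scatter with a standard deviation of 0.5 percentage points

- the flask that comes out highest in share of Z in Z plus X, or "all alike" when all lie within 1.5 percentage points (grey / amber / violet / teal / all alike)
- share of Z in Z plus X at the end, grey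
- share of Z in Z plus X at the end, amber
- share of Z in Z plus X at the end, violet
- share of Z in Z plus X at the end, teal

Elm's E, scaled by its X over Z and divided by the E charge of the new flasks, came to 0.777, with E used up ignored. This is the crossover fraction, the fraction of that charge at which the two rates match (a selectivity factor put as an amount of E). At a fraction e, the share of Z in Z plus X is e/(e+crossover).

For violet, at e = 1, I reckoned 56.3 %, and amber close to it. Grey's E trickles in while D reacts, so I took e = 0.5 and got 39.2 %. Teal I put highest, since ash read above oak at the same equivalents but colder.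

The forecast named teal, with grey 42 %, amber 54 %, violet 55 % and teal 68 %; of grey it said “D is mostly spent while E is still low”.

The flasks gave grey 30.3 %, amber 52.3 %, violet 54.4 % and teal 62.5 %, so teal came highest, and grey fell 12 points under the forecast.

    D + Z → L (k = 0.130 M⁻¹ min⁻¹, Ea = 53.0 kJ mol⁻¹)
    2 D → J (k = 0.0520 M⁻¹ min⁻¹, Ea = 68.0 kJ mol⁻¹)
    D → X (k = 7.30 × 10⁻⁴ min⁻¹, Ea = 98.0 kJ mol⁻¹)
    D + E → Z (k = 0.0420 M⁻¹ min⁻¹, Ea = 58.0 kJ mol⁻¹)
    (constants at 25 °C)

Teal had nearly come to rest: at 12.0 d it held D 0.0752 % with E at 81 % of its charge. My crossover fraction, read from elm with E used up ignored, put Z at 50.9 % of a split between Z and X at that E, which is a reckoning and not a reading of teal. At 120 d teal read 62.5 %, with Z 34.5 % and X 20.7 %. Grey, with E at 91 %, held D 0 %, and at 120 d it read 30.3 %.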